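**Retrosynthetic overview**

1. Chromene numbering O1, C2 to C8a is used; ring A is the benzene ring of the chromene and ring B the pyran ring. The prenyl ether and the free phenol are set last, by O-alkylation of the C7 hydroxyl and fluoride cleavage of a triisopropylsilyl ether on the distal phenol.
2. Key disconnection: ring B is closed at the C8a–O1 bond while ring A is held at the p-quinol (4-hydroxycyclohexa-2,5-dienone) oxidation level. O1 of a (Z)-3-hydroxy-3-methylbut-1-enyl chain on C4a adds to C8a, and loss of the C4a hydroxyl then rearomatizes ring A and delivers the C7 oxygen as the only free phenol.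
3. Enabling feature: in ring A the C7 oxygen is para to C4a and meta to C8a. A C7 carbonyl therefore makes C8a the β-carbon of a dienone, while C4a is the carbinol carbon that carries both the (Z) chain and the leaving hydroxyl; the other β-carbon, C5, is blocked by the arylethyl group.
4. The quinol ketal comes from 1,2-addition of dilithiated 2-methylbut-3-yn-2-ol (C2 to C4 and O1) to a quinone monoketal, followed by Lindlar reduction. The monoketal comes from PhI(OAc)2 oxidation of a 2-(arylethyl)-4-methoxyphenol, itself made by B-alkyl Suzuki coupling.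
5. Ring order: both benzene rings are bought; ring A is dearomatized in step 4, and ring B is formed and ring A rearomatized together in step 7.

Key step: step 7

Remark: the target has no stereocentre; compounds 9 to 12 are racemic and their configuration is erased when ring A aromatizes.

**Route**

Step 1
Reactants: 1 4-hydroxybenzaldehyde
Product: 2 4-(triisopropylsilyloxy)benzaldehyde
Conditions: TIPSCl (1.1 equiv), imidazole (2 equiv), DMF, rt
Reagents that add atoms: chlorotriisopropylsilane (TIPSCl), CC(C)[Si](Cl)(C(C)C)C(C)C
Why: Imidazole-mediated silylation of a phenol gives a hindered aryl silyl ether that should survive ylide, borane, aqueous phosphate, organolithium, hydrogenation, dilute acid and carbonate conditions and be cleaved by fluoride at the end.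

Step 2
Reactants: 2 4-(triisopropylsilyloxy)benzaldehyde
Product: 3 triisopropyl(4-vinylphenoxy)silane
Conditions: Ph3PCH3Br (1.3 equiv), KOt-Bu (1.25 equiv), THF, 0 °C to rt
Reagents that add atoms: methyltriphenylphosphonium bromide, C[P+](c1ccccc1)(c1ccccc1)c1ccccc1.[Br-]
Why: Wittig methylenation of a non-enolizable aryl aldehyde with the unstabilized ylide Ph3P=CH2 should be clean.

Step 3
Reactants: 3 triisopropyl(4-vinylphenoxy)silane; 4 2-bromo-4-methoxyphenol
Product: 6 4-methoxy-2-{2-[4-(triisopropylsilyloxy)phenyl]ethyl}phenol, via B-alkyl-9-BBN borane 5 (not isolated)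
Conditions: 3 (1.3 equiv), 9-BBN (1.35 equiv), THF, 0 °C to rt; then 4, PdCl2(dppf) (5 mol%), aq K3PO4 (4 equiv), DMF, 65 °C
Reagents that add atoms: none
Why: Anti-Markovnikov hydroboration of the styrene with 9-BBN followed by B-alkyl Suzuki–Miyaura coupling should give the bibenzyl, the extra base carrying the free phenol of 4 through as its phenoxide.

Step 4
Reactants: 6 4-methoxy-2-{2-[4-(triisopropylsilyloxy)phenyl]ethyl}phenol
Product: 7 4,4-dimethoxy-2-{2-[4-(triisopropylsilyloxy)phenyl]ethyl}cyclohexa-2,5-dien-1-one
Conditions: PhI(OAc)2 (1.1 equiv), MeOH, 0 °C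
Reagents that add atoms: methanol, CO
Why: Oxidative dearomatization of a para-methoxyphenol by PhI(OAc)2 in methanol traps the phenoxonium ion at the methoxy-bearing carbon to give the quinone monoketal, and the silyl-protected ring is not oxidized.

Step 5
Reactants: 7 4,4-dimethoxy-2-{2-[4-(triisopropylsilyloxy)phenyl]ethyl}cyclohexa-2,5-dien-1-one; 8 2-methylbut-3-yn-2-ol
Product: 9 rac-1-(3-hydroxy-3-methylbut-1-yn-1-yl)-4,4-dimethoxy-2-{2-[4-(triisopropylsilyloxy)phenyl]ethyl}cyclohexa-2,5-dien-1-ol
Conditions: 8 (2.2 equiv), n-BuLi (4.4 equiv), THF, −78 to 0 °C; then 7, −78 °C; then H2O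
Reagents that add atoms: none
Why: 1,2-Addition of a lithium acetylide to the carbonyl group of a quinone monoketal is the standard entry to 4-substituted quinol ketals and creates the racemic carbinol centre that later becomes C4a.

Step 6
Reactants: 9 rac-1-(3-hydroxy-3-methylbut-1-yn-1-yl)-4,4-dimethoxy-2-{2-[4-(triisopropylsilyloxy)phenyl]ethyl}cyclohexa-2,5-dien-1-ol
Product: 10 rac-1-[(Z)-3-hydroxy-3-methylbut-1-en-1-yl]-4,4-dimethoxy-2-{2-[4-(triisopropylsilyloxy)phenyl]ethyl}cyclohexa-2,5-dien-1-ol
Conditions: H2 (1 atm), Pd/CaCO3 poisoned with Pb(OAc)2 (Lindlar catalyst), quinoline, EtOAc, rt; filtered and used without chromatography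
Reagents that add atoms: none
Why: Lindlar semihydrogenation by syn addition of H2 should give the (Z) alkene that brings the tertiary hydroxyl within reach of the ring, while the poisoned catalyst leaves the ring alkenes and the ketal alone.

Step 7
Reactants: 10 rac-1-[(Z)-3-hydroxy-3-methylbut-1-en-1-yl]-4,4-dimethoxy-2-{2-[4-(triisopropylsilyloxy)phenyl]ethyl}cyclohexa-2,5-dien-1-ol
Product: 13 2,2-dimethyl-5-{2-[4-(triisopropylsilyloxy)phenyl]ethyl}-2H-chromen-7-ol, via p-quinol dienone 11 (not isolated), via cis-fused oxa-Michael adduct 12 (not isolated)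
Conditions: (PhO)2P(O)OH (10 mol%), H2O (5 equiv), CH2Cl2, rt; then TsOH·H2O (20 mol%), 40 °C
Reagents that add atoms: water, O
Why: The weak acid should first hydrolyse the doubly allylic ketal to p-quinol dienone 11 and then activate its C7 carbonyl so that the tertiary hydroxyl O1 adds to the unsubstituted β-carbon C8a to give adduct 12; the stronger acid should then ionize the tertiary allylic C4a hydroxyl (helped by enolization of the C7 ketone toward C8), and loss of the C8a proton gives aromatic ring A with the C7 oxygen as a free phenol. The closest known reaction types are the Brønsted acid catalysed intramolecular oxa-Michael addition of alcohols tethered to the carbinol carbon of p-quinols, and the conjugate addition with dehydrative rearomatization of p-quinols and quinone monoketals that gives meta-substituted phenols. Ring B closes in the 6-exo-trig mode by forming the C8a–O1 bond. The two stereocentres of 12 (C4a and C8a, cis because O1 is delivered from the face that carries the chain) are transient, and no stereocentre remains in 13. The step needs regioselectivity between the two β-carbons and chemoselectivity against cyclodehydration of the (Z)-ene-1,4-diol to a spiro-dihydrofuran: C5 is fully substituted so addition there is reversible and cannot aromatize, the (Z) alkene holds O1 over C8a, and the phosphoric diester should be too weak to ionize either tertiary alcohol before O1 is tied up in ring B. The product is a 2,2-dimethyl-2H-chromene of the kind routinely released by TsOH-catalysed dehydration of chroman-4-ols, so it should tolerate the second stage.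

Step 8
Reactants: 13 2,2-dimethyl-5-{2-[4-(triisopropylsilyloxy)phenyl]ethyl}-2H-chromen-7-ol; 14 1-bromo-3-methylbut-2-ene (prenyl bromide)
Product: 15 triisopropyl(4-{2-[2,2-dimethyl-7-(3-methylbut-2-en-1-yloxy)-2H-chromen-5-yl]ethyl}phenoxy)silane
Conditions: K2CO3 (2 equiv), acetone, rt
Reagents that add atoms: none
Why: Williamson O-alkylation (SN2) of the only free phenol with an allylic bromide under mild carbonate conditions should be selective because the other phenol is masked as its silyl ether.

Step 9
Reactants: 15 triisopropyl(4-{2-[2,2-dimethyl-7-(3-methylbut-2-en-1-yloxy)-2H-chromen-5-yl]ethyl}phenoxy)silane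
Product: 16 4-{2-[2,2-dimethyl-7-(3-methylbut-2-en-1-yloxy)-2H-chromen-5-yl]ethyl}phenol (CNP0337021.0)
Conditions: Bu4NF (1.1 equiv), THF, 0 °C; then H2O
Reagents that add atoms: none
Why: Fluoride-induced cleavage of the aryl silyl ether should leave the prenyl ether, the chromene alkene and the acid-sensitive pyran ring untouched.

**Compound list**

1 | 4-hydroxybenzaldehyde | O=Cc1ccc(O)cc1 | starting material
2 | 4-(triisopropylsilyloxy)benzaldehyde | O=Cc1ccc(O[Si](C(C)C)(C(C)C)C(C)C)cc1 | intermediate
3 | triisopropyl(4-vinylphenoxy)silane | C=Cc1ccc(O[Si](C(C)C)(C(C)C)C(C)C)cc1 | intermediate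
4 | 2-bromo-4-methoxyphenol | COc1ccc(O)c(Br)c1 | starting material
5 | 9-{2-[4-(triisopropylsilyloxy)phenyl]ethyl}-9-borabicyclo[3.3.1]nonane | CC(C)[Si](Oc1ccc(CCB2C3CCCC2CCC3)cc1)(C(C)C)C(C)C | intermediate
6 | 4-methoxy-2-{2-[4-(triisopropylsilyloxy)phenyl]ethyl}phenol | COc1ccc(O)c(CCc2ccc(O[Si](C(C)C)(C(C)C)C(C)C)cc2)c1 | intermediate
7 | 4,4-dimethoxy-2-{2-[4-(triisopropylsilyloxy)phenyl]ethyl}cyclohexa-2,5-dien-1-one | COC1(OC)C=CC(=O)C(CCc2ccc(O[Si](C(C)C)(C(C)C)C(C)C)cc2)=C1 | intermediate
8 | 2-methylbut-3-yn-2-ol | CC(C)(O)C#C | starting material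
9 | rac-1-(3-hydroxy-3-methylbut-1-yn-1-yl)-4,4-dimethoxy-2-{2-[4-(triisopropylsilyloxy)phenyl]ethyl}cyclohexa-2,5-dien-1-ol (racemic) | COC1(OC)C=CC(O)(C#CC(C)(C)O)C(CCc2ccc(O[Si](C(C)C)(C(C)C)C(C)C)cc2)=C1 | intermediate
10 | rac-1-[(Z)-3-hydroxy-3-methylbut-1-en-1-yl]-4,4-dimethoxy-2-{2-[4-(triisopropylsilyloxy)phenyl]ethyl}cyclohexa-2,5-dien-1-ol (racemic) | COC1(OC)C=CC(O)(/C=C\C(C)(C)O)C(CCc2ccc(O[Si](C(C)C)(C(C)C)C(C)C)cc2)=C1 | intermediate
11 | rac-4-hydroxy-4-[(Z)-3-hydroxy-3-methylbut-1-en-1-yl]-3-{2-[4-(triisopropylsilyloxy)phenyl]ethyl}cyclohexa-2,5-dien-1-one (racemic) | O=C1C=CC(O)(/C=C\C(C)(C)O)C(CCc2ccc(O[Si](C(C)C)(C(C)C)C(C)C)cc2)=C1 | intermediate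
12 | rac-cis-4a-hydroxy-2,2-dimethyl-5-{2-[4-(triisopropylsilyloxy)phenyl]ethyl}-8,8a-dihydro-2H-chromen-7(4aH)-one (racemic; relative configuration shown) | O=C1C[C@@H]2OC(C)(C)C=C[C@]2(O)C(CCc3ccc(O[Si](C(C)C)(C(C)C)C(C)C)cc3)=C1 | intermediate
13 | 2,2-dimethyl-5-{2-[4-(triisopropylsilyloxy)phenyl]ethyl}-2H-chromen-7-ol | CC1(C)C=Cc2c(CCc3ccc(O[Si](C(C)C)(C(C)C)C(C)C)cc3)cc(O)cc2O1 | intermediate
14 | 1-bromo-3-methylbut-2-ene (prenyl bromide) | CC(C)=CCBr | starting material
15 | triisopropyl(4-{2-[2,2-dimethyl-7-(3-methylbut-2-en-1-yloxy)-2H-chromen-5-yl]ethyl}phenoxy)silane | CC(C)=CCOc1cc(CCc2ccc(O[Si](C(C)C)(C(C)C)C(C)C)cc2)c2c(c1)OC(C)(C)C=C2 | intermediate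
16 | 4-{2-[2,2-dimethyl-7-(3-methylbut-2-en-1-yloxy)-2H-chromen-5-yl]ethyl}phenol | CC(C)=CCOc1cc(CCc2ccc(O)cc2)c2c(c1)OC(C)(C)C=C2 | target

**Step count and risks**

Total step count: 9. Longest linear sequence: 9 steps (1 to 16); compounds 4, 8 and 14 are bought.

Steps most likely to fail:

Step 7. The (Z)-ene-1,4-diol may ionize at the side-chain carbinol before O1 has added to C8a, so that the C4a hydroxyl closes a spiro-dihydrofuran and a dienone–phenol rearrangement with carbon migration follows; alternatively the sequence may stall at the hydrated adduct. The fallback sets out from 10 and comes back at 13 by a stepwise, cation-free sequence. Buffered hydrolysis (pyridinium p-toluenesulfonate, wet acetone, 0 °C) should allow the quinol dienone 11 to be isolated. Anionic oxa-Michael addition (KOt-Bu, 10 mol%, THF, 0 °C) should close ring B to the isolated adduct 12. Syn-dehydration of the C4a hydroxyl against the cis C8a hydrogen with the Burgess reagent (toluene, 50 °C) should give the dienone tautomer, which enolizes to 13. This fallback makes no compound outside the compound list (F0).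

Step 6. Semihydrogenation of an alkyne flanked by two quaternary carbinol carbons may be slow, and forcing it may lead to over-reduction or to hydrogenolysis of the allylic C–O bonds. The fallback sets out from 7 and comes back at 10 by adding the (Z) chain with its geometry already fixed. Ethyl (Z)-3-iodoacrylate with MeMgBr (2.2 equiv, THF, −78 °C) should give (Z)-4-iodo-2-methylbut-3-en-2-ol F1. Deprotonation with MeLi and iodine–lithium exchange with t-BuLi (2 equiv, Et2O, −78 °C) should give the configurationally stable dilithio species, whose 1,2-addition to 7 and quench with water should give 10 directly.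

Step 3. Oxidative addition into the electron-rich bromophenoxide may be slow, so that protodeboronation or β-hydride elimination of the alkyl group wins. The fallback sets out from 3 and 4 and comes back at 6. A Heck reaction (Pd(OAc)2, P(o-tol)3, Et3N, DMF, 100 °C) should give (E)-4-methoxy-2-{2-[4-(triisopropylsilyloxy)phenyl]ethenyl}phenol F2, and hydrogenation (H2, Pd/C, EtOAc, rt) should give 6.

**Further compounds**

F0 | step 7 | none | none
F1 | step 6 | (Z)-4-iodo-2-methylbut-3-en-2-ol | CC(C)(O)/C=C\I
F2 | step 3 | (E)-4-methoxy-2-{2-[4-(triisopropylsilyloxy)phenyl]ethenyl}phenol | COc1ccc(O)c(/C=C/c2ccc(O[Si](C(C)C)(C(C)C)C(C)C)cc2)c1
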